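**Plan** (chain numbered from the lactone carbonyl C1 through C4, the methyl-bearing ring carbon, C5 and C8, the two carbinol carbons, to C15, the CH2 on the furan)

- Retrosynthetic cuts, in order: the C9=C10 olefin (cross-metathesis), the lactone O–C4 bond (epoxide opening), the C2–C3 bond (enolate alkylation) and, in the furan half, the C14–C15 bond (Grignard coupling).
- Forward: (S)-linalool is silylated, oxidised and brominated at its (E)-methyl group and alkylated with an acetate enolate to give the (E)-C4=C5 tert-butyl ester. Shi epoxidation, acid-triggered closure of the butanolide (the only ring made) and desilylation follow. The furyl skipped diene comes from alkyne carboalumination and a copper-catalysed Grignard coupling, and cross-metathesis joins the halves last.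
- Stereochemistry: C8 (S) is bought with linalool. C4 (S) and C5 (R) come from reagent-controlled epoxidation of the (E)-olefin and stereospecific opening with inversion at C4. C12=C13 (E) comes from syn-carboalumination and C9=C10 (E) from the metathesis.
- Enabling feature: the butanolide ring oxygen sits on the quaternary ring carbon C4, the exocyclic neighbour C5 carries a hydroxyl anti to it, and the carbonyl carbon C1 is three bonds from C4. This is the imprint of a 5-exo opening of a (4R,5R)-4,5-epoxide by its own ester carbonyl oxygen.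

Key step: step 6

Assumption: (S)-(+)-linalool (coriandrol) of high enantiomeric purity, 3-(chloromethyl)furan and pent-1-en-4-yne are taken as purchasable compounds.

**Step 1**
Reactants: 1 (S)-(+)-linalool [(3S)-3,7-dimethylocta-1,6-dien-3-ol]
Product: 2 triethyl{[(3S)-3,7-dimethylocta-1,6-dien-3-yl]oxy}silane
Conditions: Et3SiOTf (1.2 equiv), 2,6-lutidine (2 equiv), CH2Cl2, −78 to 0 °C
Reagents that add atoms: triethylsilyl trifluoromethanesulfonate CC[Si](CC)(CC)OS(=O)(=O)C(F)(F)F
Why: Silyl ether formation with a silyl triflate and a hindered base is reliable for tertiary alcohols and masks the C8 oxygen against bromination in step 3 and against attack on the epoxide in step 6; no stereocentre is touched.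

**Step 2**
Reactants: 2 triethyl{[(3S)-3,7-dimethylocta-1,6-dien-3-yl]oxy}silane
Product: 3 (2E,6S)-2,6-dimethyl-6-[(triethylsilyl)oxy]octa-2,7-dien-1-ol
Conditions: SeO2 (0.3 equiv), t-BuOOH (3 equiv), salicylic acid (0.1 equiv), CH2Cl2, rt
Reagents that add atoms: tert-butyl hydroperoxide CC(C)(C)OO (terminal oxygen source; the oxygen is passed on by the catalytic selenium dioxide O=[Se]=O)
Why: Selenium dioxide allylic oxidation (ene reaction, then [2,3]-sigmatropic shift) attacks the more substituted olefin terminus at the methyl trans to the chain and should give the (E)-allylic alcohol, while the vinyl group has no allylic hydrogen and stays intact.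

**Step 3**
Reactants: 3 (2E,6S)-2,6-dimethyl-6-[(triethylsilyl)oxy]octa-2,7-dien-1-ol
Product: 4 {[(3S,6E)-8-bromo-3,7-dimethylocta-1,6-dien-3-yl]oxy}triethylsilane
Conditions: CBr4 (1.2 equiv), PPh3 (1.3 equiv), 2,6-lutidine (0.2 equiv), CH2Cl2, 0 °C
Reagents that add atoms: carbon tetrabromide BrC(Br)(Br)Br
Why: The Appel reaction replaces the primary allylic hydroxyl by bromide through SN2 displacement of the oxyphosphonium group under neutral conditions, so neither the (E)-olefin nor the acid-labile tertiary allylic silyl ether should suffer.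

**Step 4**
Reactants: 4 {[(3S,6E)-8-bromo-3,7-dimethylocta-1,6-dien-3-yl]oxy}triethylsilane; 5 tert-butyl acetate
Product: 7 tert-butyl (4E,8S)-4,8-dimethyl-8-[(triethylsilyl)oxy]deca-4,9-dienoate, via lithium enolate of tert-butyl acetate 6 (not isolated)
Conditions: LiN(iPr)2 (1.3 equiv), 5 (1.3 equiv), THF, −78 °C; then 4, DMPU, −78 to −30 °C
Reagents that add atoms: none
Why: Ester enolate alkylation by a primary allylic bromide proceeds by SN2 at the α-carbon, adds C1–C2 with the (E)-C4=C5 geometry unchanged, and the bulky tert-butyl ester suppresses self-condensation while providing the leaving group needed in step 6.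

**Step 5**
Reactants: 7 tert-butyl (4E,8S)-4,8-dimethyl-8-[(triethylsilyl)oxy]deca-4,9-dienoate
Product: 8 tert-butyl 3-[(2R,3R)-2-methyl-3-{(3S)-3-methyl-3-[(triethylsilyl)oxy]pent-4-en-1-yl}oxiran-2-yl]propanoate
Conditions: 1,2:4,5-di-O-isopropylidene-β-D-erythro-hexo-2,3-diulopyranose (D-fructose-derived Shi ketone, 0.3 equiv), Oxone (2KHSO5·KHSO4·K2SO4), K2CO3, n-Bu4NHSO4 (cat.), aq. Na2B4O7 buffer (pH about 10.5), MeCN/CH2(OMe)2, 0 °C
Reagents that add atoms: potassium peroxymonosulfate [K+].[O-]S(=O)(=O)OO
Why: In the Shi asymmetric epoxidation the chiral dioxirane transfers oxygen through a spiro transition state to one face of the electron-rich (E)-trisubstituted olefin, which should give the (4R,5R)-epoxide under reagent control (the remote C8 centre has no say), while the hindered monosubstituted vinyl group reacts far more slowly.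

**Step 6**
Reactants: 8 tert-butyl 3-[(2R,3R)-2-methyl-3-{(3S)-3-methyl-3-[(triethylsilyl)oxy]pent-4-en-1-yl}oxiran-2-yl]propanoate
Product: 10 (5S)-5-{(1R,4S)-1-hydroxy-4-methyl-4-[(triethylsilyl)oxy]hex-5-en-1-yl}-5-methyloxolan-2-one, via 2-tert-butoxyoxolanylium ion 9 (not isolated)
Conditions: (+)-camphor-10-sulfonic acid (0.2 equiv), CH2Cl2, 0 °C
Reagents that add atoms: none
Why: Protonation of the epoxide weakens the tertiary C4–O bond, and the ester carbonyl oxygen, held four atoms away, displaces it from the rear to give the dialkoxycarbenium ion 9, which sheds its tert-butyl group as 2-methylpropene and returns the proton, so the acid is catalytic. The closest known reaction type is the acid-mediated lactonisation of epoxy tert-butyl esters used to terminate epoxide-opening cascades. The butanolide closes in the 5-exo-tet mode. C4 becomes (S) by inversion of the (R)-epoxide carbon, because the tether can only reach the face opposite the departing oxygen, and C5 stays (R) because its C–O bond is never broken, so the anti O/OH pattern follows from the (E)-olefin geometry. The step needs regioselectivity (attack at C4, not 6-endo at C5) and chemoselectivity (ester oxygen, not the C8 oxygen): the first is secured by the cation-stabilising tertiary carbon together with the five-membered transition state, the second by the bulky triethylsilyl cap on O8 and by catalytic acid at 0 °C, which should leave the tertiary allylic ether un-ionised.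

**Step 7**
Reactants: 10 (5S)-5-{(1R,4S)-1-hydroxy-4-methyl-4-[(triethylsilyl)oxy]hex-5-en-1-yl}-5-methyloxolan-2-one
Product: 11 (5S)-5-[(1R,4S)-1,4-dihydroxy-4-methylhex-5-en-1-yl]-5-methyloxolan-2-one
Conditions: HF·pyridine, pyridine, THF, 0 °C to rt
Reagents that add atoms: none
Why: Fluoride-driven desilylation under buffered conditions frees the tertiary allylic alcohol, needed free for the metathesis, without opening the lactone or ionising the allylic C–O bond.

**Step 8**
Reactants: 12 pent-1-en-4-yne
Product: 15 (2E)-3-methylhexa-2,5-dien-1-ol, via alkenyldimethylalane 13 (not isolated), via lithium alkenylalanate 14 (not isolated)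
Conditions: AlMe3 (2 equiv), Cp2ZrCl2 (0.2 equiv), CH2Cl2, 0 °C to rt; volatiles removed; n-BuLi (1 equiv), THF/hexane, 0 °C; (CH2O)n, rt; H2O work-up
Reagents that add atoms: trimethylaluminium C[Al](C)C; formaldehyde (as paraformaldehyde) C=O
Why: Zirconium-catalysed methylalumination (Negishi carboalumination) adds methyl and aluminium syn across the terminal alkyne with the metal on the terminal carbon, which fixes the (E)-trisubstituted olefin, and the alanate is hydroxymethylated by formaldehyde with retention; the isolated alkene does not react under these conditions.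

**Step 9**
Reactants: 15 (2E)-3-methylhexa-2,5-dien-1-ol
Product: 16 (2E)-1-chloro-3-methylhexa-2,5-diene
Conditions: PPh3 (1.3 equiv), CCl4, reflux
Reagents that add atoms: carbon tetrachloride ClC(Cl)(Cl)Cl
Why: Appel-type chlorination converts the primary allylic alcohol into the chloride by SN2 displacement without allylic transposition or loss of the (E)-geometry.

**Step 10**
Reactants: 16 (2E)-1-chloro-3-methylhexa-2,5-diene; 17 3-(chloromethyl)furan
Product: 19 3-[(3E)-4-methylhepta-3,6-dien-1-yl]furan, via furan-3-ylmethylmagnesium chloride 18 (not isolated)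
Conditions: 17, Mg turnings, THF, 0 °C to rt (slow addition); then 16, Li2CuCl4 (3 mol%), THF, 0 °C
Reagents that add atoms: none
Why: Copper-catalysed coupling of a benzylic-type Grignard reagent with a primary allylic chloride (Kochi-type sp3–sp3 coupling) takes place at the α-carbon with retention of the olefin geometry and forms the C14–C15 bond.

**Step 11**
Reactants: 11 (5S)-5-[(1R,4S)-1,4-dihydroxy-4-methylhex-5-en-1-yl]-5-methyloxolan-2-one; 19 3-[(3E)-4-methylhepta-3,6-dien-1-yl]furan
Product: 20 (5S)-5-[(1R,4S,5E,8E)-11-(furan-3-yl)-1,4-dihydroxy-4,8-dimethylundeca-5,8-dien-1-yl]-5-methyloxolan-2-one (CNP0151262.1)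
Conditions: 19 (3 equiv), second-generation Hoveyda–Grubbs catalyst RuCl2(H2IMes)(=CH-C6H4-2-OiPr) (10 mol%, in portions), 1,4-benzoquinone (20 mol%), CH2Cl2, 40 °C
Reagents that add atoms: none
Why: Olefin cross-metathesis between a readily dimerising terminal olefin used in excess and a tertiary allylic alcohol that does not homodimerise should favour the cross product, the quaternary carbinol next to the new double bond enforces the (E)-geometry, and the trisubstituted olefin, furan, lactone and free hydroxyls are inert to the ruthenium carbene while benzoquinone suppresses double-bond migration in the skipped diene.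

**Compound list**

1 | (S)-(+)-linalool, (3S)-3,7-dimethylocta-1,6-dien-3-ol | C=C[C@@](C)(O)CCC=C(C)C | starting material
2 | triethyl{[(3S)-3,7-dimethylocta-1,6-dien-3-yl]oxy}silane | C=C[C@@](C)(O[Si](CC)(CC)CC)CCC=C(C)C | intermediate
3 | (2E,6S)-2,6-dimethyl-6-[(triethylsilyl)oxy]octa-2,7-dien-1-ol | C=C[C@@](C)(O[Si](CC)(CC)CC)CC/C=C(\C)CO | intermediate
4 | {[(3S,6E)-8-bromo-3,7-dimethylocta-1,6-dien-3-yl]oxy}triethylsilane | C=C[C@@](C)(O[Si](CC)(CC)CC)CC/C=C(\C)CBr | intermediate
5 | tert-butyl acetate | CC(=O)OC(C)(C)C | starting material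
6 | lithium enolate of tert-butyl acetate (not isolated) | C=C(O[Li])OC(C)(C)C | intermediate
7 | tert-butyl (4E,8S)-4,8-dimethyl-8-[(triethylsilyl)oxy]deca-4,9-dienoate | C=C[C@@](C)(O[Si](CC)(CC)CC)CC/C=C(\C)CCC(=O)OC(C)(C)C | intermediate
8 | tert-butyl 3-[(2R,3R)-2-methyl-3-{(3S)-3-methyl-3-[(triethylsilyl)oxy]pent-4-en-1-yl}oxiran-2-yl]propanoate | C=C[C@@](C)(O[Si](CC)(CC)CC)CC[C@H]1O[C@]1(C)CCC(=O)OC(C)(C)C | intermediate
9 | (5S)-2-tert-butoxy-5-{(1R,4S)-1-hydroxy-4-methyl-4-[(triethylsilyl)oxy]hex-5-en-1-yl}-5-methyl-4,5-dihydro-3H-furan-1-ium (not isolated) | C=C[C@@](C)(O[Si](CC)(CC)CC)CC[C@@H](O)[C@]1(C)CCC(OC(C)(C)C)=[O+]1 | intermediate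
10 | (5S)-5-{(1R,4S)-1-hydroxy-4-methyl-4-[(triethylsilyl)oxy]hex-5-en-1-yl}-5-methyloxolan-2-one | C=C[C@@](C)(O[Si](CC)(CC)CC)CC[C@@H](O)[C@]1(C)CCC(=O)O1 | intermediate
11 | (5S)-5-[(1R,4S)-1,4-dihydroxy-4-methylhex-5-en-1-yl]-5-methyloxolan-2-one | C=C[C@@](C)(O)CC[C@@H](O)[C@]1(C)CCC(=O)O1 | intermediate
12 | pent-1-en-4-yne | C=CCC#C | starting material
13 | dimethyl[(1E)-2-methylpenta-1,4-dien-1-yl]alane (not isolated) | C=CC/C(C)=C/[Al](C)C | intermediate
14 | lithium butyldimethyl[(1E)-2-methylpenta-1,4-dien-1-yl]alanate (not isolated) | [Li+].C=CC/C(C)=C/[Al-](C)(C)CCCC | intermediate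
15 | (2E)-3-methylhexa-2,5-dien-1-ol | C=CC/C(C)=C/CO | intermediate
16 | (2E)-1-chloro-3-methylhexa-2,5-diene | C=CC/C(C)=C/CCl | intermediate
17 | 3-(chloromethyl)furan | ClCc1ccoc1 | starting material
18 | (furan-3-ylmethyl)magnesium chloride (not isolated) | Cl[Mg]Cc1ccoc1 | intermediate
19 | 3-[(3E)-4-methylhepta-3,6-dien-1-yl]furan | C=CC/C(C)=C/CCc1ccoc1 | intermediate
20 | (5S)-5-[(1R,4S,5E,8E)-11-(furan-3-yl)-1,4-dihydroxy-4,8-dimethylundeca-5,8-dien-1-yl]-5-methyloxolan-2-one | C/C(=C\CCc1ccoc1)C/C=C/[C@@](C)(O)CC[C@@H](O)[C@]1(C)CCC(=O)O1 | target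

**Step count**

Total step count: 11. Longest linear sequence: 8 steps (steps 1–7 and 11, from 1); the furan branch (steps 8–10) joins in step 11.

**Steps most likely to fail**

Step 11 (cross-metathesis). The diene 19 may dimerise faster than it engages the hindered carbinol 11, its terminal double bond may migrate into conjugation through ruthenium hydride species, and E control may be incomplete. The fallback forms the C10–C11 single bond by cross-coupling in place of the C9=C10 double bond by metathesis. It sets out from 11 and from the Grignard reagent 18 and comes back at the target 20.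
- Cross-metathesis of 11 with an excess of vinylboronic acid pinacol ester, a partner without a skipped diene (second-generation Hoveyda–Grubbs catalyst RuCl2(H2IMes)(=CH-C6H4-2-OiPr), CH2Cl2, 40 °C), should give the (E)-alkenylboronate (5S)-5-[(1R,4S,5E)-1,4-dihydroxy-4-methyl-6-(4,4,5,5-tetramethyl-1,3,2-dioxaborolan-2-yl)hex-5-en-1-yl]-5-methyloxolan-2-one F1.
- Coupling of 18 with 1-chloro-3-methylbut-2-ene (Li2CuCl4 cat., THF, 0 °C) gives 3-(4-methylpent-3-en-1-yl)furan F2.
- SeO2/t-BuOOH oxidation of its (E)-methyl group gives (2E)-5-(furan-3-yl)-2-methylpent-2-en-1-ol F3.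
- CBr4/PPh3 gives 3-[(3E)-5-bromo-4-methylpent-3-en-1-yl]furan F4.
- Suzuki–Miyaura allyl–alkenyl coupling of F1 with F4 (Pd(PPh3)4, aq. K2CO3, THF, 40 °C) should join C10 to C11 with both olefin geometries retained and deliver 20.

Step 6 (key lactonisation). The C8 silyloxy oxygen may attack C5 to close a tetrahydrofuran, the silyl group may be lost before ring closure, or the tertiary allylic ether may ionise under the external acid. The fallback changes the nucleophile to a free carboxylic acid that opens the epoxide by its own acidity, with no added strong acid. It sets out from 4 and comes back at 10.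
- Alkylation of the lithium enolate of methyl acetate with 4 (LiN(iPr)2, THF, −78 °C) gives methyl (4E,8S)-4,8-dimethyl-8-[(triethylsilyl)oxy]deca-4,9-dienoate F5.
- Shi epoxidation as in step 5 gives methyl 3-[(2R,3R)-2-methyl-3-{(3S)-3-methyl-3-[(triethylsilyl)oxy]pent-4-en-1-yl}oxiran-2-yl]propanoate F6.
- Saponification (LiOH, THF/H2O, 0 °C to rt) and acidification to about pH 4 with aqueous citric acid release 3-[(2R,3R)-2-methyl-3-{(3S)-3-methyl-3-[(triethylsilyl)oxy]pent-4-en-1-yl}oxiran-2-yl]propanoic acid F7, which is not isolated and should cyclise in the same 5-exo, invertive sense to 10.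

Step 10 (copper-catalysed Grignard coupling). Wurtz-type self-coupling may occur while the furylmethyl Grignard reagent forms, and SN2′ attack at the γ-carbon of the allylic chloride may compete. The fallback replaces the sp3–sp3 allylic substitution by an sp3–sp2 Negishi coupling onto the furan ring. It sets out from 12 (through the alanate 14 of step 8) and comes back at 19.
- Reaction of 14 with oxirane (THF, 0 °C to rt) gives (3E)-4-methylhepta-3,6-dien-1-ol F8.
- I2, PPh3 and imidazole (CH2Cl2, 0 °C) give (4E)-7-iodo-4-methylhepta-1,4-diene F9.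
- Zinc insertion (Zn dust, LiCl, THF) gives [(3E)-4-methylhepta-3,6-dien-1-yl]zinc iodide F10, which is not isolated.
- Negishi coupling of F10 with 3-bromofuran (PdCl2(dppf), THF, 50 °C) should give 19.

**Further compounds**

F1 | step 11 | (5S)-5-[(1R,4S,5E)-1,4-dihydroxy-4-methyl-6-(4,4,5,5-tetramethyl-1,3,2-dioxaborolan-2-yl)hex-5-en-1-yl]-5-methyloxolan-2-one | CC1(C)OB(/C=C/[C@@](C)(O)CC[C@@H](O)[C@]2(C)CCC(=O)O2)OC1(C)C
F2 | step 11 | 3-(4-methylpent-3-en-1-yl)furan | CC(C)=CCCc1ccoc1
F3 | step 11 | (2E)-5-(furan-3-yl)-2-methylpent-2-en-1-ol | OC/C(C)=C/CCc1ccoc1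
F4 | step 11 | 3-[(3E)-5-bromo-4-methylpent-3-en-1-yl]furan | BrC/C(C)=C/CCc1ccoc1
F5 | step 6 | methyl (4E,8S)-4,8-dimethyl-8-[(triethylsilyl)oxy]deca-4,9-dienoate | C=C[C@@](C)(O[Si](CC)(CC)CC)CC/C=C(\C)CCC(=O)OC
F6 | step 6 | methyl 3-[(2R,3R)-2-methyl-3-{(3S)-3-methyl-3-[(triethylsilyl)oxy]pent-4-en-1-yl}oxiran-2-yl]propanoate | C=C[C@@](C)(O[Si](CC)(CC)CC)CC[C@H]1O[C@]1(C)CCC(=O)OC
F7 | step 6 | 3-[(2R,3R)-2-methyl-3-{(3S)-3-methyl-3-[(triethylsilyl)oxy]pent-4-en-1-yl}oxiran-2-yl]propanoic acid | C=C[C@@](C)(O[Si](CC)(CC)CC)CC[C@H]1O[C@]1(C)CCC(=O)O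
F8 | step 10 | (3E)-4-methylhepta-3,6-dien-1-ol | C=CC/C(C)=C/CCO
F9 | step 10 | (4E)-7-iodo-4-methylhepta-1,4-diene | C=CC/C(C)=C/CCI
F10 | step 10 | [(3E)-4-methylhepta-3,6-dien-1-yl]zinc iodide | C=CC/C(C)=C/CC[Zn]I
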